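**Retrosynthetic overview**
1. The last bond made is C6–O: the target comes from a 6β,7β:8α,9α-bis-epoxide and 4-hydroxybenzoic acid by regioselective carboxylysis, which sets C6 and frees the 7β-OH.
2. Both epoxides come from a dauca-6,8-dien-4β-ol: hydroxyl-directed β-epoxidation of C6=C7, then α-epoxidation of C8=C9.
3. The dienol comes from a bicyclic linear dienone by deconjugative α-protonation (H-5) and isopropyl addition to C4, both anti to the angular methyl.
4. The dienone comes from elimination of an aldol adduct whose seven-membered ring is closed by ring-closing metathesis (this ring is formed second).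
5. The cyclopentanone (five-membered ring, present from the start) comes from 3-ethoxycyclopent-2-enone, a homomethallyl Grignard reagent and a catalytic asymmetric Me3Al conjugate addition, which sets the C1 quaternary centre and is the only reagent-controlled stereocentre.

Assumption: compounds 1 and 2 are bought as catalogue chemicals, the phosphoramidite enantiomer in step 2 is the one that gives the 3S ketone (its antipode is equally available), and positions are given in daucane numbering (C1 quaternary ring-fusion carbon with CH3, C2–C3 ring CH2, C4 carbinol carbon with i-Pr, C5 ring-fusion CH, C6–C10 the remaining seven-ring carbons, CH3 on C8; β is the face of the C1 methyl).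

Step 1
Reactants: 1 4-bromo-2-methylbut-1-ene; 2 3-ethoxycyclopent-2-en-1-one
Product: 5 3-(3-methylbut-3-en-1-yl)cyclopent-2-en-1-one, via Grignard reagent 3 (not isolated), via ethoxy carbinol 4 (not isolated)
Conditions: Mg, THF, 40 °C; then 2, 0 °C; 1 M HCl, 23 °C
Reagents that add atoms: none
Why: Stork–Danheiser alkylative carbonyl transposition, in which the Grignard reagent adds 1,2 to the vinylogous ester and acid work-up hydrolyses the enol ether and eliminates water to give the 3-substituted enone, with no stereocentre formed.

Step 2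
Reactants: 5 3-(3-methylbut-3-en-1-yl)cyclopent-2-en-1-one; 6 acrolein
Product: 8 (3S)-2-(1-hydroxyprop-2-en-1-yl)-3-methyl-3-(3-methylbut-3-en-1-yl)cyclopentan-1-one (diastereomer mixture at C2 and the carbinol carbon), via dimethylaluminium enolate 7 (not isolated)
Conditions: Me3Al (1.5 equiv), Cu(O2CC4H3S) (copper thiophene-2-carboxylate, 2 mol %), biphenol-derived phosphoramidite with a bis[(S)-1-(2-naphthyl)ethyl]amino group (4 mol %), Et2O, −30 °C; then 6 (3 equiv), −78 °C; 1 M HCl
Reagents that add atoms: trimethylaluminium, C[Al](C)C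
Why: Copper-catalysed asymmetric conjugate addition of Me3Al creates the quaternary C1 stereocentre under ligand control, and the regiodefined aluminium enolate is trapped in an aldol addition with acrolein whose two new centres need no control because both are erased in step 4.

Step 3
Reactants: 8 (3S)-2-(1-hydroxyprop-2-en-1-yl)-3-methyl-3-(3-methylbut-3-en-1-yl)cyclopentan-1-one
Product: 9 (3aS)-8-hydroxy-3a,6-dimethyl-3,3a,4,5,8,8a-hexahydroazulen-1(2H)-one (diastereomer mixture at C8 and C8a)
Conditions: second-generation Grubbs catalyst (5 mol %), CH2Cl2 (5 mM), 40 °C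
Reagents that add atoms: none
Why: Ring-closing metathesis between the 1,1-disubstituted alkene and the vinyl carbinol closes the seven-membered ring as its trisubstituted C7=C8 alkene and sets no stereocentre.

Step 4
Reactants: 9 (3aS)-8-hydroxy-3a,6-dimethyl-3,3a,4,5,8,8a-hexahydroazulen-1(2H)-one
Product: 13 (3aR,8aR)-3a,6-dimethyl-3,3a,4,8a-tetrahydroazulen-1(2H)-one, via allylic mesylate 10 (not isolated), via conjugated dienone 11 (not isolated), via potassium trienolate 12 (not isolated)
Conditions: MsCl, Et3N, THF, 0 °C; then KOt-Bu (6 equiv), t-BuOH, 0 to 23 °C, 1 h; inverse quench into AcOH/H2O, 0 °C; used crude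
Reagents that add atoms: none
Why: Mesylation and E1cB elimination funnel all diastereomers into the linear dienone, equilibrating deprotonation gives the fully conjugated trienolate, and kinetic deconjugative α-protonation at C5 from the α-face, opposite the pseudo-axial C1 methyl, sets the trans ring fusion (H-5 α) and places the diene at C6–C9.

Step 5
Reactants: 13 (3aR,8aR)-3a,6-dimethyl-3,3a,4,8a-tetrahydroazulen-1(2H)-one
Product: 14 (1R,3aR,8aR)-3a,6-dimethyl-1-(propan-2-yl)-1,2,3,3a,4,8a-hexahydroazulen-1-ol (dauca-6,8-dien-4β-ol)
Conditions: i-PrMgCl (3 equiv), CeCl3 (3 equiv), THF, −78 °C; aq NH4Cl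
Reagents that add atoms: isopropylmagnesium chloride, CC(C)[Mg]Cl
Why: Imamoto organocerium 1,2-addition, which adds to the ketone without enolising the acidic C5–H, delivers isopropyl to the carbonyl face anti to the 1,3-related angular methyl (α-face) and so gives the 4β tertiary alcohol.

Step 6
Reactants: 14 dauca-6,8-dien-4β-ol
Product: 15 (1R,4R,5S,6S,7R)-6,7-epoxydauc-8-en-4-ol (6β,7β-epoxide, 4β-OH, H-5 α)
Conditions: VO(acac)2 (5 mol %), t-BuOOH (1.5 equiv), 2,6-lutidine, CH2Cl2, 0 °C
Reagents that add atoms: tert-butyl hydroperoxide, CC(C)(C)OO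
Why: Vanadium-catalysed hydroxyl-directed epoxidation, in which the 4β-OH (homoallylic and cis to C6 on the cyclopentane) binds the vanadium peroxide and delivers oxygen only to C6=C7 and only to its β-face, leaving the more electron-rich but undirected C8=C9 alkene untouched.

Step 7
Reactants: 15 6β,7β-epoxydauc-8-en-4β-ol
Product: 16 (1R,4R,5S,6S,7S,8S,9S)-6,7:8,9-diepoxydaucan-4-ol (6β,7β:8α,9α-bis-epoxide)
Conditions: dimethyldioxirane (1.2 equiv), acetone/CH2Cl2, −20 °C
Reagents that add atoms: dimethyldioxirane, CC1(C)OO1
Why: Dioxirane epoxidation (neutral, so the vinyl epoxide survives) of the remaining trisubstituted alkene occurs on the α-face, anti both to the adjacent 6β,7β-epoxide oxygen and to the C1 methyl, giving the 8α,9α-epoxide.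

Step 8
Reactants: 16 6β,7β:8α,9α-diepoxydaucan-4β-ol; 17 4-hydroxybenzoic acid
Product: 18 (1R,4R,5S,6R,7S,8R,9S)-8,9-epoxy-4,7-dihydroxydaucan-6-yl 4-hydroxybenzoate (6α-ester, 4β,7β-diol, 8α,9α-epoxide)
Conditions: trans-N,N′-bis(3,5-di-tert-butylsalicylidene)-1,2-cyclohexanediaminocobalt (divalent cobalt precatalyst, 5 mol %, enantiomer matched for opening at C6), 17 (1.5 equiv), i-Pr2NEt (1.0 equiv), air, t-BuOMe/THF, 23 °C
Reagents that add atoms: none
Why: Proposed new method: a chiral salen cobalt carboxylate (trivalent cobalt, formed in the flask from the precatalyst, 17 and air) should open only the cis-disubstituted 6β,7β-epoxide, one cobalt centre activating the epoxide oxygen and a second delivering the carboxylate in an SN2 attack at C6 from the α-face (inversion gives the 6α-ester and frees the 7β-OH), because attack at C7 is retarded by the adjacent fully substituted C8–O centre, the trisubstituted 8,9-epoxide is too hindered for the bimetallic pathway, the carboxylic acid outcompetes the far less acidic phenol for cobalt, and the catalyst enantiomer is chosen to be matched for C6, the closest known reaction type being the salen cobalt-catalysed ring opening of meso-epoxides with benzoic acids and the catalyst-controlled regioselective opening of enantioenriched epoxides, neither of which has been shown on a vicinal bis-epoxide or with a free hydroxy acid.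

**Compound list**
1 | 4-bromo-2-methylbut-1-ene | CC(=C)CCBr | starting material
2 | 3-ethoxycyclopent-2-en-1-one | CCOC1=CC(=O)CC1 | starting material
3 | (3-methylbut-3-en-1-yl)magnesium bromide | CC(=C)CC[Mg]Br | intermediate
4 | 3-ethoxy-1-(3-methylbut-3-en-1-yl)cyclopent-2-en-1-ol (present as its magnesium alkoxide) | CCOC1=CC(O)(CCC(C)=C)CC1 | intermediate
5 | 3-(3-methylbut-3-en-1-yl)cyclopent-2-en-1-one | O=C1C=C(CCC(C)=C)CC1 | intermediate
6 | acrolein | C=CC=O | starting material
7 | dimethylaluminium enolate of (S)-3-methyl-3-(3-methylbut-3-en-1-yl)cyclopentanone (enolate towards C2) | C[Al](C)OC1=C[C@@](C)(CCC(C)=C)CC1 | intermediate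
8 | (3S)-2-(1-hydroxyprop-2-en-1-yl)-3-methyl-3-(3-methylbut-3-en-1-yl)cyclopentan-1-one, diastereomer mixture | O=C1CC[C@](C)(CCC(C)=C)C1C(O)C=C | intermediate
9 | (3aS)-8-hydroxy-3a,6-dimethyl-3,3a,4,5,8,8a-hexahydroazulen-1(2H)-one, diastereomer mixture | O=C1CC[C@]2(C)CCC(C)=CC(O)C12 | intermediate
10 | methanesulfonate of 9 | O=C1CC[C@]2(C)CCC(C)=CC(OS(C)(=O)=O)C12 | intermediate
11 | (3aS)-3a,6-dimethyl-3,3a,4,5-tetrahydroazulen-1(2H)-one (linear dienone) | O=C1CC[C@]2(C)CCC(C)=CC=C12 | intermediate
12 | potassium trienolate of 11 | [K+].[O-]C1=C2C=CC(C)=CC[C@@]2(C)CC1 | intermediate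
13 | (3aR,8aR)-3a,6-dimethyl-3,3a,4,8a-tetrahydroazulen-1(2H)-one (trans-fused, H-5 α) | O=C1CC[C@]2(C)CC=C(C)C=C[C@@H]12 | intermediate
14 | (1R,3aR,8aR)-3a,6-dimethyl-1-(propan-2-yl)-1,2,3,3a,4,8a-hexahydroazulen-1-ol (dauca-6,8-dien-4β-ol) | CC(C)[C@]1(O)CC[C@]2(C)CC=C(C)C=C[C@H]21 | intermediate
15 | (1R,4R,5S,6S,7R)-6,7-epoxydauc-8-en-4-ol (6β,7β-epoxide) | CC(C)[C@]1(O)CC[C@]2(C)CC=C(C)[C@H]3O[C@H]3[C@H]21 | intermediate
16 | (1R,4R,5S,6S,7S,8S,9S)-6,7:8,9-diepoxydaucan-4-ol (6β,7β:8α,9α) | CC(C)[C@]1(O)CC[C@]2(C)C[C@@H]3O[C@]3(C)[C@H]4O[C@H]4[C@H]21 | intermediate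
17 | 4-hydroxybenzoic acid | OC(=O)c1ccc(O)cc1 | starting material
18 | (1R,4R,5S,6R,7S,8R,9S)-8,9-epoxy-4,7-dihydroxydaucan-6-yl 4-hydroxybenzoate (CNP0290052.1) | CC(C)[C@]1(O)CC[C@]2(C)C[C@@H]3O[C@]3(C)[C@@H](O)[C@H](OC(=O)c3ccc(O)cc3)[C@H]21 | target

**Totals**
Total step count: 8. Longest linear sequence: 8 steps (the route is fully linear from 1 and 2).

**Three steps most likely to fail**

Step 4 (face and site of the deconjugative protonation). If substrate control by the angular methyl gives a poor trans:cis ratio at C5, or protonation at C7 competes, the fallback replaces it by catalyst-controlled protonation of a palladium enolate. It sets out from 9: step 4 is run as far as potassium trienolate 12, which is quenched at −78 °C with allyl chloroformate to give the isolable allyl trienyl carbonate F1. F1 is then treated with Pd(OAc)2, (S)-t-Bu-PHOX and formic acid (4 Å molecular sieves, 1,4-dioxane, 40 °C), a known decarboxylative enantioselective protonation, where the ligand is chosen to reinforce α-face protonation at C5. The fallback comes back to the route at 13.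

Step 6 (directed epoxidation by a hindered tertiary homoallylic alcohol on a conjugated diene; the vinyl epoxide is labile to vanadium). The fallback reverses the order of the two epoxidations and relies on substrate control instead of metal direction. It sets out from 14: one equivalent of dimethyldioxirane at −40 °C epoxidises the more electron-rich trisubstituted C8=C9 alkene anti to the C1 methyl to give 8α,9α-epoxydauc-6-en-4β-ol F2. Buffered mCPBA (NaHCO3, CH2Cl2, 0 °C) then epoxidises C6=C7 anti to the first epoxide and syn to the hydrogen-bonding 4β-OH (Henbest effect). It comes back at 16.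

Step 8 (the proposed new carboxylysis: regiochemistry C6 versus C7, survival of the 8,9-epoxide, carboxyl versus phenol). The fallback uses known stoichiometric chelation control and a protected nucleophile. It sets out from 16: Ti(OiPr)4 (1.5 equiv) and 4-(benzyloxy)benzoic acid in CH2Cl2 at 23 °C, where titanium bound to the 4β-OH activates only the neighbouring 6β,7β-epoxide, give the benzyl-protected ester F3. Hydrogenolysis (H2, Pd/C, EtOAc) removes the benzyl group under neutral conditions that leave both the ester and the epoxide intact. It comes back at 18.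

**Further compounds**
F1 | step 4 | allyl (R)-3a,6-dimethyl-2,3,3a,4-tetrahydroazulen-1-yl carbonate (allyl trienyl carbonate) | C=CCOC(=O)OC1=C2C=CC(C)=CC[C@@]2(C)CC1
F2 | step 6 | 8α,9α-epoxydauc-6-en-4β-ol | CC(C)[C@]1(O)CC[C@]2(C)C[C@@H]3O[C@]3(C)C=C[C@H]21
F3 | step 8 | 8α,9α-epoxy-4β,7β-dihydroxydaucan-6α-yl 4-(benzyloxy)benzoate | CC(C)[C@]1(O)CC[C@]2(C)C[C@@H]3O[C@]3(C)[C@@H](O)[C@H](OC(=O)c3ccc(OCc4ccccc4)cc3)[C@H]21
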